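Numbering follows the chromone skeleton; primed locants belong to the aromatic chromone unit. Compound numbers are those of the steps and of the compound list.

## Analysis of the target

The target is an unsymmetrical ether of two 2-(2-phenylethyl)chromone units: an aromatic 7′-hydroxychromone and a 5,6,7,8-tetrahydrochromone, joined through the C5 oxygen of the latter and C6′ of the former. The carbocycle of the tetrahydrochromone (C4a, C5, C6, C7, C8, C8a) carries four contiguous oxygenated stereocentres, (5S,6S,7R,8S), related 5,6-trans, 6,7-cis and 7,8-trans. C4a and C8a are the sp2 carbons shared with the 4-pyranone. C5 and C8 are allylic to the pyranone double bond, so the tetrol can lose water or aryloxide and aromatise under strong acid, strong base or heat. The C5–O aryl bond behaves like a benzyl-type ether toward hydrogenolysis and Lewis acids, and both pyranone rings are vinylogous esters that tolerate neither strong nucleophiles nor strong base. The hardest bond is the hindered secondary alkyl aryl ether: C6′ is para to the ring oxygen and meta to the carbonyl, so nucleophilic aromatic substitution has no activation, and C5 must keep its configuration. The strategy rests on reading C4a–C5–C6–C7–C8–C8a as a hexose chain: C5 to C8 have exactly the configuration of C2 to C5 of D-galactose, with C4a as C1 and C8a as C6. The only ring bond without a stereocentre is C4a=C8a, and it is also the enol-ether double bond of the pyranone, so closing it by enol-ether metathesis builds the ring and delivers the nucleophilic alkene needed for pyranone annulation.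

## Retrosynthetic reasoning

**Protecting groups last.** Target 27 is traced to phenol 26, which carries only the 6,7-acetonide and a silyl ether on O8; both fall in one aqueous acid step. Phenol 26 comes from benzyl ether 25. The C8 oxygen is given a silyl ether rather than a benzyl ether so that no slow hydrogenolysis of a hindered alkyl benzyl ether has to be run beside the labile C5–O aryl bond.

**The C5–O–C6′ ether.** Cutting O–C6′ (not C5–O) gives tetrahydrochromone alcohol 19 and bromochromone 24. A palladium-catalysed C–O coupling never breaks the C5–O bond, so the configuration at C5, which already comes correct from the sugar, is kept. A displacement at C5 would need the epimeric alcohol, and the arene offers no handle for nucleophilic aromatic substitution.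

**The aromatic chromone.** Bromochromone 24 is cut at C2′–C3′ and O1′–C2′ into acetophenone 21 and ester 22 (Claisen condensation to diketone 23, then cyclodehydration). Acetophenone 21 comes from the commercial bromoresacetophenone 20 by selective benzylation of the non-chelated hydroxyl.

**The pyranone of the tetrahydrochromone.** Alcohol 19 comes from its 4-methoxybenzyl ether 18. In 18 the bonds C4–C4a and O1–C8a are cut, which leads to cyclic methyl enol ether 13 and acylketene 16, released thermally from dioxinone 15. The enol ether is the right partner because its nucleophilic carbon is C4a and its oxygen-bearing carbon is C8a, so the regiochemistry of the [4+2] addition is fixed, and the methoxy group of adduct 17 leaves to aromatise the pyranone. Dioxinone 15 is the γ-benzylation product of commercial dioxinone 14.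

**The carbocycle (key disconnection).** Enol ether 13 is opened at C4a=C8a to diene 12, which has a vinyl group on C5 and a 1-methoxyvinyl group on C8. This is the only ring bond whose formation creates no stereocentre, so all four stereocentres can be bought rather than made. The forward reaction must load the catalyst at the vinyl group and close a six-membered ring onto a hindered, electron-rich 1,1-disubstituted alkene.

**The two alkene termini.** The 1-methoxyvinyl group of 12 is the methylenation product of methyl ester 11, so no regiochemical question about the enol ether can arise. Ester 11 comes from acid 10 and primary alcohol 9, that is, from oxidation of the sugar C6.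

**Differentiating O5 and O6 of the sugar.** Alcohol 9 is reached from bis-silyl ether 8 by selective cleavage of the primary silyl ether, and 8 from the mono-silyl alkenol 7. Silylating both oxygens and then freeing the primary one avoids an alkoxide next to a silyl ether, and makes any silyl shift during the preceding olefination irrelevant.

**The vinyl terminus and the sugar.** Alkenol 7 is the Wittig methylenation product of lactol 6, whose C1 becomes C4a. Lactol 6 is unmasked from thioglycoside 5, and 5 is assembled from commercial thiogalactoside 1 by acetonide formation on the cis-3,4-diol (3, via mixed acetal 2), silylation of O6 (4) and 4-methoxybenzylation of O2.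

## Alternatives that were turned down

**Alternative 1:** The pyranone bonds C4–C4a and O1–C8a are formed last, on a cyclitol that already carries the aryloxy group and three benzyl ethers. In the forward step, acylketene 16, released from dioxinone 15 in hot toluene, would add to the silyl enol ether A2 (taken here as the TBS enol ether), and loss of silanol would give the tetra-O-benzyl ether A1.
- For: it is the most convergent plan. The base-sensitive pyranone appears only at the end, so the aryl ether could be made on a plain cyclitol alcohol. On that point it is stronger than the chosen route, which has to run a palladium coupling on a tetrahydrochromone.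
- Against: the difficulty moves into A2. No way to build the carbocycle is offered. A regiodefined C4a=C8a silyl enol ether would have to be made from a C8a ketone by enolisation toward C4a and away from C8, and the C4a enolate has the C5 aryloxide as a β-leaving group (E1cB, loss of the C5 stereocentre). The electrophilic chromone would have to survive that enolisation. The bulky aryloxy group sits next to the carbon that must attack the ketene. Four benzyl ethers would then be hydrogenolysed beside the C5–O aryl bond.
- Comparison: both plans use the same annulation. The chosen route runs it on a small enol ether whose double-bond position is fixed by metathesis, and brings in the chromone unit only afterwards. What it gives up in convergence it gains in a regiocertain enol ether and in all four stereocentres being secured before any sensitive group is present.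

**Alternative 2:** The benzene ring of the aromatic chromone is disconnected at C6′–C7′, and the ether oxygen is introduced as an enol ether. In the forward step, Ac2O/NaOAc would dehydrate pyranylacetic acid A4 to dienylketene A5, whose 6π-electrocyclisation and tautomerisation would give the phenol, isolated as acetate A3.
- For: it avoids the secondary alkyl–aryl C–O coupling altogether, which is the weakest step of the chosen route, and here it is clearly stronger. The 6′,7′-dioxygenation pattern arises regiospecifically.
- Against: A4 still contains the complete tetrahydrochromone alcohol, so the carbocycle and its pyranone have to be built first by other chemistry. The hindered C5 hydroxyl must then be O-vinylated onto a trisubstituted pyranone that carries an acetic acid side chain, a vinylogous β-keto acid prone to decarboxylation. The acid-labile enol ether link has to survive hot anhydride. Several linear steps are spent on the most valuable intermediate.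
- Comparison: one risky coupling is exchanged for a multi-step sequence with its own risks. The chosen route offers instead a two-step chromone partner (24) and a single fragment union.

**Alternative 3:** The carbocycle is closed at C4a–C5 by a Ferrier carbocyclisation of a D-mannose-derived enopyranoside. Catalytic Hg(OCOCF3)2 (divalent mercury) in aqueous acetone would convert the 6-deoxyhex-5-enopyranoside A7 (taken as the methyl α-glycoside) into the hydroxy ketone A6 by oxymercuration, ring opening and intramolecular aldol addition.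
- For: the ring closure is robust and scalable, needs no air-sensitive catalyst, works with uniform benzyl protection, and delivers the C8a ketone and the C5 hydroxyl directly with C6 to C8 from mannose C2 to C4. On reliability of ring formation, and probably on step count to the carbocycle, it is stronger than the chosen route.
- Against: C5 is a new stereocentre set by the aldol step rather than taken from the sugar. A6 is a β-hydroxy ketone: any enol or enolate toward C4a for the pyranone annulation has the C5 oxygen as a β-leaving group, and enolisation must also be steered away from C8. A mercury salt is needed, and three benzyl ethers must later be hydrogenolysed next to the C5–O aryl bond.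
- Comparison: the chosen route pays with a longer protecting-group sequence and a sensitive molybdenum catalyst. In return it makes no stereocentre, and the enol ether is formed regiospecifically without ever passing through a free β-alkoxy ketone.

Key step: step 11

## Route

Assumption: lactol 6 is carried forward as the anomeric mixture, since both anomers open to the same aldehyde.

The diene and the ring-closed enol ether of the key step are compounds 12 and 13. They carry O5-PMB, the 6,7-acetonide and O8-TBS (target numbering).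

Step 1
Reactants: 1 phenyl 1-thio-β-D-galactopyranoside
Product: 3 phenyl 3,4-O-isopropylidene-1-thio-β-D-galactopyranoside, via mixed acetal 2 (not isolated)
Conditions: Me2C(OMe)2, CSA (cat.), 23 °C; Et3N; then MeOH/H2O (10:1), 60 °C
Reagents that add atoms: 2,2-dimethoxypropane, COC(C)(C)OC
Why: Acid-catalysed transacetalisation places the dioxolane on the cis-3,4-diol; the acyclic mixed acetal formed at O6 is far more labile than the cyclic acetal and is cleaved selectively in aqueous methanol.

Step 2
Reactants: 3 phenyl 3,4-O-isopropylidene-1-thio-β-D-galactopyranoside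
Product: 4 phenyl 6-O-(tert-butyldimethylsilyl)-3,4-O-isopropylidene-1-thio-β-D-galactopyranoside
Conditions: TBSCl, imidazole, DMF, 0 °C
Reagents that add atoms: tert-butyldimethylsilyl chloride, CC(C)(C)[Si](C)(C)Cl
Why: Sterically controlled silylation; the primary 6-hydroxyl reacts much faster than the flanked secondary 2-hydroxyl.

Step 3
Reactants: 4 phenyl 6-O-(tert-butyldimethylsilyl)-3,4-O-isopropylidene-1-thio-β-D-galactopyranoside
Product: 5 phenyl 6-O-(tert-butyldimethylsilyl)-3,4-O-isopropylidene-2-O-(4-methoxybenzyl)-1-thio-β-D-galactopyranoside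
Conditions: NaH, PMBCl, Bu4NI (cat.), DMF, 0 → 23 °C
Reagents that add atoms: 4-methoxybenzyl chloride, COc1ccc(CCl)cc1
Why: Williamson etherification of the only free hydroxyl; PMB is put on O2 (the future C5 oxygen) because it can later be removed oxidatively beside silyl ether, acetonide and pyranone.

Step 4
Reactants: 5 phenyl 6-O-(tert-butyldimethylsilyl)-3,4-O-isopropylidene-2-O-(4-methoxybenzyl)-1-thio-β-D-galactopyranoside
Product: 6 6-O-(tert-butyldimethylsilyl)-3,4-O-isopropylidene-2-O-(4-methoxybenzyl)-D-galactopyranose (anomeric mixture)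
Conditions: NBS, acetone/H2O (9:1), −15 °C
Reagents that add atoms: water, O
Why: Oxidative thioglycoside hydrolysis: bromination at sulfur, departure of the sulfenyl bromide and capture of the oxocarbenium ion by water; the cold, brief conditions spare PMB, silyl ether and acetonide.

Step 5
Reactants: 6 6-O-(tert-butyldimethylsilyl)-3,4-O-isopropylidene-2-O-(4-methoxybenzyl)-D-galactopyranose
Product: 7 7-O-(tert-butyldimethylsilyl)-1,2-dideoxy-4,5-O-isopropylidene-3-O-(4-methoxybenzyl)-D-galacto-hept-1-enitol (free 6-OH)
Conditions: Ph3PCH3Br, KN(SiMe3)2, THF, −78 → 23 °C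
Reagents that add atoms: methyltriphenylphosphonium bromide, C[P+](c1ccccc1)(c1ccccc1)c1ccccc1.[Br-]
Why: Wittig methylenation of the open-chain aldehyde tautomer of the lactol, standard for 2-O-alkyl aldoses; excess ylide at low temperature limits epimerisation α to the aldehyde, and a silyl shift from O7 to the freed O6 alkoxide is harmless because step 6 silylates both oxygens.

Step 6
Reactants: 7 7-O-(tert-butyldimethylsilyl)-1,2-dideoxy-4,5-O-isopropylidene-3-O-(4-methoxybenzyl)-D-galacto-hept-1-enitol
Product: 8 6,7-bis-O-(tert-butyldimethylsilyl)-1,2-dideoxy-4,5-O-isopropylidene-3-O-(4-methoxybenzyl)-D-galacto-hept-1-enitol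
Conditions: TBSOTf, 2,6-lutidine, CH2Cl2, −78 → 0 °C
Reagents that add atoms: tert-butyldimethylsilyl trifluoromethanesulfonate, CC(C)(C)[Si](C)(C)OS(=O)(=O)C(F)(F)F
Why: Silyl triflate with lutidine silylates the hindered hydroxyl without generating an alkoxide; both possible mono-silyl regioisomers of 7 converge on 8.

Step 7
Reactants: 8 6,7-bis-O-(tert-butyldimethylsilyl)-1,2-dideoxy-4,5-O-isopropylidene-3-O-(4-methoxybenzyl)-D-galacto-hept-1-enitol
Product: 9 6-O-(tert-butyldimethylsilyl)-1,2-dideoxy-4,5-O-isopropylidene-3-O-(4-methoxybenzyl)-D-galacto-hept-1-enitol (free 7-OH)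
Conditions: HF·pyridine, pyridine, THF, 0 °C
Reagents that add atoms: none
Why: Buffered fluoride cleaves the unhindered primary TBS ether much faster than the secondary one next to the dioxolane (steric differentiation of silyl ethers); acetonide and PMB are stable in the buffered medium.

Step 8
Reactants: 9 6-O-(tert-butyldimethylsilyl)-1,2-dideoxy-4,5-O-isopropylidene-3-O-(4-methoxybenzyl)-D-galacto-hept-1-enitol
Product: 10 2-O-(tert-butyldimethylsilyl)-6,7-dideoxy-3,4-O-isopropylidene-5-O-(4-methoxybenzyl)-L-galacto-hept-6-enonic acid (sugar C6 oxidised; numbering reversed)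
Conditions: TEMPO (cat.), PhI(OAc)2, CH2Cl2/H2O (2:1), 23 °C
Reagents that add atoms: water, O
Why: Oxoammonium oxidation of the primary alcohol to the aldehyde, whose hydrate is oxidised on to the acid; alkene, PMB ether and secondary silyl ether are untouched and the transient α-silyloxy aldehyde never meets base.

Step 9
Reactants: 10 2-O-(tert-butyldimethylsilyl)-6,7-dideoxy-3,4-O-isopropylidene-5-O-(4-methoxybenzyl)-L-galacto-hept-6-enonic acid
Product: 11 methyl 2-O-(tert-butyldimethylsilyl)-6,7-dideoxy-3,4-O-isopropylidene-5-O-(4-methoxybenzyl)-L-galacto-hept-6-enonate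
Conditions: MeI, KHCO3, DMF, 23 °C
Reagents that add atoms: iodomethane, CI
Why: Carboxylate O-alkylation; bicarbonate is too weak a base to enolise the α-silyloxy ester or to trigger β-elimination of the acetonide oxygen.

Step 10
Reactants: 11 methyl 2-O-(tert-butyldimethylsilyl)-6,7-dideoxy-3,4-O-isopropylidene-5-O-(4-methoxybenzyl)-L-galacto-hept-6-enonate
Product: 12 (3S,4R,5R,6S)-3-(tert-butyldimethylsilyloxy)-4,5-(isopropylidenedioxy)-2-methoxy-6-(4-methoxybenzyloxy)octa-1,7-diene
Conditions: Cp2TiMe2, toluene, 70 °C, dark; filtration through basic alumina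
Reagents that add atoms: dimethyltitanocene Cp2TiMe2, C[Ti](C)(C1C=CC=C1)C1C=CC=C1
Why: Petasis methylenation: thermolysis gives Cp2Ti=CH2, which olefinates the ester carbonyl through an oxatitanacyclobutane; the reagent is non-basic, so the α-stereocentre is safe, and the enol ether is formed at one position only.

Step 11
Reactants: 12 (3S,4R,5R,6S)-3-(tert-butyldimethylsilyloxy)-4,5-(isopropylidenedioxy)-2-methoxy-6-(4-methoxybenzyloxy)octa-1,7-diene
Product: 13 (3S,4R,5R,6S)-6-(tert-butyldimethylsilyloxy)-4,5-(isopropylidenedioxy)-1-methoxy-3-(4-methoxybenzyloxy)cyclohex-1-ene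
Conditions: Mo(N-2,6-iPr2C6H3)(CHCMe2Ph)[OCMe(CF3)2]2 (hexavalent molybdenum, 20 mol %), C6H6 (0.01 M), 60 °C, Ar
Reagents that add atoms: none
Why: The molybdenum alkylidene undergoes [2+2] cycloaddition with the monosubstituted vinyl group and cycloreversion leaves the metal as an alkylidene on C4a. This alkylidene adds intramolecularly to the 1-methoxyvinyl group, and collapse of the metallacyclobutane forms C4a=C8a and Mo=CH2, which re-enters the cycle with loss of ethene. The closest known reaction type is ring-closing metathesis of olefinic enol ethers to cyclic enol ethers with molybdenum alkylidenes. The single ring closes as a cyclohexene from a 1,7-diene; the cis-dioxolane holds both arms on the same side, so closure to the cis-fused bicycle should outrun intermolecular metathesis at high dilution. No stereocentre is formed; C5 to C8 (target numbering) come unchanged from galactose C2 to C5. The step needs chemoselective loading at the vinyl group, which its monosubstitution secures against the hindered, electron-rich 1,1-disubstituted enol ether. It also needs the double bond to stay at C4a=C8a, which the hydride-free molybdenum catalyst and the absence of protic groups secure. PMB ether, silyl ether and acetonide are spectators.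

Step 12
Reactants: 14 2,2,6-trimethyl-4H-1,3-dioxin-4-one
Product: 15 2,2-dimethyl-6-(2-phenylethyl)-4H-1,3-dioxin-4-one
Conditions: LiN(iPr)2, THF, −78 °C; BnBr, DMPU, −78 → −20 °C
Reagents that add atoms: benzyl bromide, BrCc1ccccc1
Why: γ-Deprotonation gives the lithium dienolate, which is alkylated at the γ-carbon by the reactive benzylic halide in the presence of a polar cosolvent (vinylogous enolate alkylation).

Step 13
Reactants: 13 (3S,4R,5R,6S)-6-(tert-butyldimethylsilyloxy)-4,5-(isopropylidenedioxy)-1-methoxy-3-(4-methoxybenzyloxy)cyclohex-1-ene; 15 2,2-dimethyl-6-(2-phenylethyl)-4H-1,3-dioxin-4-one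
Product: 18 (5S,6R,7R,8S)-8-(tert-butyldimethylsilyloxy)-6,7-(isopropylidenedioxy)-5-(4-methoxybenzyloxy)-2-(2-phenylethyl)-5,6,7,8-tetrahydro-4H-chromen-4-one, via acylketene 16 (not isolated), via methoxydihydropyranone adduct 17 (not isolated)
Conditions: toluene, 110 °C, slow addition of 15; then PPTS (cat.), 60 °C
Reagents that add atoms: none
Why: Retro-[4+2] of 15 releases acylketene 16, which reacts as an electron-poor 1-oxadiene with the enol ether (acylketene–enol ether hetero-Diels–Alder annulation): the ketene carbon bonds to nucleophilic C4a and the acyl oxygen to C8a. Acid-catalysed loss of methanol from the ketal-type C8a of 17 gives the 4-pyranone and erases the two transient stereocentres.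

Step 14
Reactants: 18 (5S,6R,7R,8S)-8-(tert-butyldimethylsilyloxy)-6,7-(isopropylidenedioxy)-5-(4-methoxybenzyloxy)-2-(2-phenylethyl)-5,6,7,8-tetrahydro-4H-chromen-4-one
Product: 19 (5S,6R,7R,8S)-8-(tert-butyldimethylsilyloxy)-5-hydroxy-6,7-(isopropylidenedioxy)-2-(2-phenylethyl)-5,6,7,8-tetrahydro-4H-chromen-4-one
Conditions: DDQ, CH2Cl2/pH 7 buffer (10:1), 0 °C
Reagents that add atoms: none
Why: Oxidative PMB cleavage: DDQ oxidises the electron-rich benzyl ether to an oxocarbenium ion that is hydrolysed; silyl ether, acetonide and the electron-poor pyranone are inert.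

Step 15
Reactants: 20 1-(5-bromo-2,4-dihydroxyphenyl)ethanone
Product: 21 1-[4-(benzyloxy)-5-bromo-2-hydroxyphenyl]ethanone
Conditions: BnBr, K2CO3, acetone, 56 °C
Reagents that add atoms: benzyl bromide, BrCc1ccccc1
Why: The 2-hydroxyl is locked in a hydrogen bond to the acetyl group, so the free, more acidic 4-hydroxyl is benzylated selectively (Williamson etherification).

Step 16
Reactants: 21 1-[4-(benzyloxy)-5-bromo-2-hydroxyphenyl]ethanone; 22 ethyl 3-phenylpropanoate
Product: 24 7-(benzyloxy)-6-bromo-2-(2-phenylethyl)-4H-chromen-4-one, via diketone 23 (not isolated)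
Conditions: NaH, THF, 65 °C; AcOH; then H2SO4 (cat.), AcOH, 50 °C
Reagents that add atoms: none
Why: Crossed Claisen condensation of the phenoxide–enolate of 21 with the ester gives the 1,3-diketone, which cyclodehydrates under acid to the chromone (classical 2-alkylchromone synthesis); aryl bromide and benzyl ether are unaffected.

Step 17
Reactants: 19 (5S,6R,7R,8S)-8-(tert-butyldimethylsilyloxy)-5-hydroxy-6,7-(isopropylidenedioxy)-2-(2-phenylethyl)-5,6,7,8-tetrahydro-4H-chromen-4-one; 24 7-(benzyloxy)-6-bromo-2-(2-phenylethyl)-4H-chromen-4-one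
Product: 25 7-(benzyloxy)-6-{[(5S,6R,7R,8S)-8-(tert-butyldimethylsilyloxy)-6,7-(isopropylidenedioxy)-4-oxo-2-(2-phenylethyl)-5,6,7,8-tetrahydro-4H-chromen-5-yl]oxy}-2-(2-phenylethyl)-4H-chromen-4-one
Conditions: Pd2(dba)3 (zerovalent palladium), RockPhos, Cs2CO3, toluene, 90 °C
Reagents that add atoms: none
Why: Palladium-catalysed C–O cross-coupling of a secondary alcohol with an aryl bromide: oxidative addition of 24, alkoxide exchange and C–O reductive elimination, which the bulky di-tert-butylbiarylphosphine favours over β-hydride elimination. The C5–O bond of 19 is never broken, so the configuration at C5 is retained.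

Step 18
Reactants: 25 7-(benzyloxy)-6-{[(5S,6R,7R,8S)-8-(tert-butyldimethylsilyloxy)-6,7-(isopropylidenedioxy)-4-oxo-2-(2-phenylethyl)-5,6,7,8-tetrahydro-4H-chromen-5-yl]oxy}-2-(2-phenylethyl)-4H-chromen-4-one
Product: 26 6-{[(5S,6R,7R,8S)-8-(tert-butyldimethylsilyloxy)-6,7-(isopropylidenedioxy)-4-oxo-2-(2-phenylethyl)-5,6,7,8-tetrahydro-4H-chromen-5-yl]oxy}-7-hydroxy-2-(2-phenylethyl)-4H-chromen-4-one
Conditions: H2 (1 atm), Pd/C, EtOAc, 23 °C, stopped after one equivalent of H2
Reagents that add atoms: none
Why: Hydrogenolysis of the aryl benzyl ether, the fastest-reacting group present; stopping after one equivalent should leave the chromone C2′=C3′ bond and the C5–O aryl ether intact.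

Step 19
Reactants: 26 6-{[(5S,6R,7R,8S)-8-(tert-butyldimethylsilyloxy)-6,7-(isopropylidenedioxy)-4-oxo-2-(2-phenylethyl)-5,6,7,8-tetrahydro-4H-chromen-5-yl]oxy}-7-hydroxy-2-(2-phenylethyl)-4H-chromen-4-one
Product: 27 7-hydroxy-2-(2-phenylethyl)-6-{[(5S,6S,7R,8S)-6,7,8-trihydroxy-4-oxo-2-(2-phenylethyl)-5,6,7,8-tetrahydro-4H-chromen-5-yl]oxy}-4H-chromen-4-one (CNP0248258.1)
Conditions: TFA/H2O (9:1), 0 → 23 °C
Reagents that add atoms: none
Why: Aqueous acid hydrolyses the cis-fused acetonide and the secondary silyl ether in one operation; with the pyranone carbonyl protonated the ring is electron-poor, which disfavours ionisation at C5 or C8.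

## Compound list

1 | phenyl 1-thio-β-D-galactopyranoside | OC[C@H]1O[C@@H](Sc2ccccc2)[C@H](O)[C@@H](O)[C@H]1O | starting material
2 | phenyl 3,4-O-isopropylidene-6-O-(2-methoxypropan-2-yl)-1-thio-β-D-galactopyranoside (mixed acetal) | COC(C)(C)OC[C@H]1O[C@@H](Sc2ccccc2)[C@H](O)[C@H]2OC(C)(C)O[C@H]21 | intermediate
3 | phenyl 3,4-O-isopropylidene-1-thio-β-D-galactopyranoside | OC[C@H]1O[C@@H](Sc2ccccc2)[C@H](O)[C@H]2OC(C)(C)O[C@H]21 | intermediate
4 | phenyl 6-O-(tert-butyldimethylsilyl)-3,4-O-isopropylidene-1-thio-β-D-galactopyranoside | CC(C)(C)[Si](C)(C)OC[C@H]1O[C@@H](Sc2ccccc2)[C@H](O)[C@H]2OC(C)(C)O[C@H]21 | intermediate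
5 | phenyl 6-O-(tert-butyldimethylsilyl)-3,4-O-isopropylidene-2-O-(4-methoxybenzyl)-1-thio-β-D-galactopyranoside | CC(C)(C)[Si](C)(C)OC[C@H]1O[C@@H](Sc2ccccc2)[C@H](OCc2ccc(OC)cc2)[C@H]2OC(C)(C)O[C@H]21 | intermediate
6 | 6-O-(tert-butyldimethylsilyl)-3,4-O-isopropylidene-2-O-(4-methoxybenzyl)-D-galactopyranose (anomeric mixture) | CC(C)(C)[Si](C)(C)OC[C@H]1OC(O)[C@H](OCc2ccc(OC)cc2)[C@H]2OC(C)(C)O[C@H]21 | intermediate
7 | 7-O-(tert-butyldimethylsilyl)-1,2-dideoxy-4,5-O-isopropylidene-3-O-(4-methoxybenzyl)-D-galacto-hept-1-enitol | C=C[C@H](OCc1ccc(OC)cc1)[C@@H](OC1(C)C)[C@@H](O1)[C@H](O)CO[Si](C)(C)C(C)(C)C | intermediate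
8 | 6,7-bis-O-(tert-butyldimethylsilyl)-1,2-dideoxy-4,5-O-isopropylidene-3-O-(4-methoxybenzyl)-D-galacto-hept-1-enitol | C=C[C@H](OCc1ccc(OC)cc1)[C@@H](OC1(C)C)[C@@H](O1)[C@H](O[Si](C)(C)C(C)(C)C)CO[Si](C)(C)C(C)(C)C | intermediate
9 | 6-O-(tert-butyldimethylsilyl)-1,2-dideoxy-4,5-O-isopropylidene-3-O-(4-methoxybenzyl)-D-galacto-hept-1-enitol | C=C[C@H](OCc1ccc(OC)cc1)[C@@H](OC1(C)C)[C@@H](O1)[C@H](O[Si](C)(C)C(C)(C)C)CO | intermediate
10 | 2-O-(tert-butyldimethylsilyl)-6,7-dideoxy-3,4-O-isopropylidene-5-O-(4-methoxybenzyl)-L-galacto-hept-6-enonic acid | C=C[C@H](OCc1ccc(OC)cc1)[C@@H](OC1(C)C)[C@@H](O1)[C@H](O[Si](C)(C)C(C)(C)C)C(=O)O | intermediate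
11 | methyl 2-O-(tert-butyldimethylsilyl)-6,7-dideoxy-3,4-O-isopropylidene-5-O-(4-methoxybenzyl)-L-galacto-hept-6-enonate | C=C[C@H](OCc1ccc(OC)cc1)[C@@H](OC1(C)C)[C@@H](O1)[C@H](O[Si](C)(C)C(C)(C)C)C(=O)OC | intermediate
12 | (3S,4R,5R,6S)-3-(tert-butyldimethylsilyloxy)-4,5-(isopropylidenedioxy)-2-methoxy-6-(4-methoxybenzyloxy)octa-1,7-diene | C=C[C@H](OCc1ccc(OC)cc1)[C@@H](OC1(C)C)[C@@H](O1)[C@H](O[Si](C)(C)C(C)(C)C)C(=C)OC | intermediate
13 | (3S,4R,5R,6S)-6-(tert-butyldimethylsilyloxy)-4,5-(isopropylidenedioxy)-1-methoxy-3-(4-methoxybenzyloxy)cyclohex-1-ene | COC1=C[C@H](OCc2ccc(OC)cc2)[C@@H](OC2(C)C)[C@@H](O2)[C@@H]1O[Si](C)(C)C(C)(C)C | intermediate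
14 | 2,2,6-trimethyl-4H-1,3-dioxin-4-one | CC1=CC(=O)OC(C)(C)O1 | starting material
15 | 2,2-dimethyl-6-(2-phenylethyl)-4H-1,3-dioxin-4-one | O=C1C=C(CCc2ccccc2)OC(C)(C)O1 | intermediate
16 | 3-oxo-5-phenylpent-1-en-1-one (acylketene) | O=C=CC(=O)CCc1ccccc1 | intermediate
17 | (5S,6R,7R,8S)-8-(tert-butyldimethylsilyloxy)-6,7-(isopropylidenedioxy)-8a-methoxy-5-(4-methoxybenzyloxy)-2-(2-phenylethyl)-4a,5,6,7,8,8a-hexahydro-4H-chromen-4-one (C4a/C8a unassigned) | O=C1C=C(CCc3ccccc3)OC2(OC)C1[C@H](OCc1ccc(OC)cc1)[C@@H](OC1(C)C)[C@@H](O1)[C@@H]2O[Si](C)(C)C(C)(C)C | intermediate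
18 | (5S,6R,7R,8S)-8-(tert-butyldimethylsilyloxy)-6,7-(isopropylidenedioxy)-5-(4-methoxybenzyloxy)-2-(2-phenylethyl)-5,6,7,8-tetrahydro-4H-chromen-4-one | O=c1cc(CCc2ccccc2)oc2c1[C@H](OCc1ccc(OC)cc1)[C@@H](OC1(C)C)[C@@H](O1)[C@@H]2O[Si](C)(C)C(C)(C)C | intermediate
19 | (5S,6R,7R,8S)-8-(tert-butyldimethylsilyloxy)-5-hydroxy-6,7-(isopropylidenedioxy)-2-(2-phenylethyl)-5,6,7,8-tetrahydro-4H-chromen-4-one | O=c1cc(CCc2ccccc2)oc2c1[C@H](O)[C@@H](OC1(C)C)[C@@H](O1)[C@@H]2O[Si](C)(C)C(C)(C)C | intermediate
20 | 1-(5-bromo-2,4-dihydroxyphenyl)ethanone | CC(=O)c1cc(Br)c(O)cc1O | starting material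
21 | 1-[4-(benzyloxy)-5-bromo-2-hydroxyphenyl]ethanone | CC(=O)c1cc(Br)c(OCc2ccccc2)cc1O | intermediate
22 | ethyl 3-phenylpropanoate | CCOC(=O)CCc1ccccc1 | starting material
23 | 1-[4-(benzyloxy)-5-bromo-2-hydroxyphenyl]-5-phenylpentane-1,3-dione | O=C(CC(=O)CCc1ccccc1)c1cc(Br)c(OCc2ccccc2)cc1O | intermediate
24 | 7-(benzyloxy)-6-bromo-2-(2-phenylethyl)-4H-chromen-4-one | O=c1cc(CCc2ccccc2)oc2cc(OCc3ccccc3)c(Br)cc12 | intermediate
25 | 7-(benzyloxy)-6-{[(5S,6R,7R,8S)-8-(tert-butyldimethylsilyloxy)-6,7-(isopropylidenedioxy)-4-oxo-2-(2-phenylethyl)-5,6,7,8-tetrahydro-4H-chromen-5-yl]oxy}-2-(2-phenylethyl)-4H-chromen-4-one | O=c1cc(CCc2ccccc2)oc2c1[C@H](Oc1cc3c(=O)cc(CCc4ccccc4)oc3cc1OCc1ccccc1)[C@@H](OC1(C)C)[C@@H](O1)[C@@H]2O[Si](C)(C)C(C)(C)C | intermediate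
26 | 6-{[(5S,6R,7R,8S)-8-(tert-butyldimethylsilyloxy)-6,7-(isopropylidenedioxy)-4-oxo-2-(2-phenylethyl)-5,6,7,8-tetrahydro-4H-chromen-5-yl]oxy}-7-hydroxy-2-(2-phenylethyl)-4H-chromen-4-one | O=c1cc(CCc2ccccc2)oc2c1[C@H](Oc1cc3c(=O)cc(CCc4ccccc4)oc3cc1O)[C@@H](OC1(C)C)[C@@H](O1)[C@@H]2O[Si](C)(C)C(C)(C)C | intermediate
27 | 7-hydroxy-2-(2-phenylethyl)-6-{[(5S,6S,7R,8S)-6,7,8-trihydroxy-4-oxo-2-(2-phenylethyl)-5,6,7,8-tetrahydro-4H-chromen-5-yl]oxy}-4H-chromen-4-one | O=c1cc(CCc2ccccc2)oc2c1[C@H](Oc1cc3c(=O)cc(CCc4ccccc4)oc3cc1O)[C@@H](O)[C@@H](O)[C@@H]2O | target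

## Step count and least certain steps

Total: 19 steps. Longest linear sequence: 16 steps (steps 1–11, 13, 14, 17, 18, 19). Step 12 and steps 15–16 are side branches.

**Step 11 (key step).** Most likely failure: stalled turnover, because loading at the vinyl group is slowed by the neighbouring PMB-oxygenated carbon and closure onto the 1,1-disubstituted enol ether next to the bulky silyl ether is slow, so that catalyst decomposition or intermolecular metathesis takes over. The second-generation Grubbs catalyst RuCl2(=CHPh)(H2IMes)(PCy3) would be only a change of conditions. The fallback changes the ring-forming event: it sets out from ester 11 and returns at enol ether 13 without passing through diene 12. A titanium ethylidene reagent (TiCl4, Zn, PbCl2 (cat.), TMEDA, CH3CHBr2, THF, 65 °C) would exchange onto the terminal vinyl group and the resulting titanium alkylidene would olefinate the ester carbonyl intramolecularly, forming C4a=C8a by carbonyl olefination rather than by alkene metathesis. This fallback makes no compound outside the list (F0).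

**Step 17.** Most likely failure: β-hydride elimination from the palladium alkoxide (oxidation at C5 and reduction of the aryl bromide), slow C–O reductive elimination at the electron-rich, ortho-alkoxylated aryl group, or carbonate-induced deprotonation at C8 followed by elimination and aromatisation. The fallback replaces retentive arylation by displacement with inversion; it sets out from alcohol 19 and bromide 24 and returns at 25. Dess–Martin oxidation of 19 would give C5 ketone F1, and NaBH4/CeCl3·7H2O in MeOH at −78 °C, with hydride delivered to the face opposite the acetonide, would give the 5-epi alcohol F2. In parallel, bromide 24 would be borylated (B2pin2, Pd(dppf)Cl2 (divalent palladium), KOAc, dioxane, 90 °C) to pinacol boronate F3 and oxidised with NaBO3·4H2O to phenol F4. A Mitsunobu reaction of F2 with F4 (PPh3, DIAD, toluene, 0 → 23 °C) would invert C5 and give 25.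

**Step 13.** Most likely failure: the hindered trisubstituted enol ether captures the transient acylketene too slowly, so the ketene dimerises, or adduct 17 loses the PMB-oxygen at C5 by β-elimination instead of methanol at C8a. The fallback builds the pyranone stepwise; it sets out from enol ether 13 and returns at 18. Vilsmeier formylation (POCl3/DMF, CH2Cl2, 0 °C, then aqueous NaOAc) would give aldehyde F5. Aldol addition of the kinetic lithium enolate of 4-phenylbutan-2-one (LiN(iPr)2, THF, −78 °C) would give hydroxy ketone F6, and Dess–Martin oxidation would give diketone F7. Catalytic PPTS would then close O1–C8a with loss of methanol to give 18.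

**Step 18.** Most likely failure: over-reduction, either hydrogenolysis of the pyranone-activated C5–O aryl bond or saturation of the chromone C2′=C3′ bond, before debenzylation is complete. The fallback removes the need for hydrogen by changing the phenol protecting group; it sets out from bromide 24 and returns at target 27. BCl3 (CH2Cl2, −78 °C) would give bromophenol F8, and MOMCl/iPr2NEt would give MOM ether F9. Coupling of F9 with alcohol 19 under the conditions of step 17 would give MOM-protected ether F10, and TFA/H2O would remove MOM, acetonide and silyl ether together to give 27.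

## Further compounds

F0 | step 11 | none | none
F1 | step 17 | (6S,7R,8S)-8-(tert-butyldimethylsilyloxy)-6,7-(isopropylidenedioxy)-2-(2-phenylethyl)-7,8-dihydro-4H-chromene-4,5(6H)-dione | O=c1cc(CCc2ccccc2)oc2c1C(=O)[C@@H](OC1(C)C)[C@@H](O1)[C@@H]2O[Si](C)(C)C(C)(C)C
F2 | step 17 | (5R,6R,7R,8S)-8-(tert-butyldimethylsilyloxy)-5-hydroxy-6,7-(isopropylidenedioxy)-2-(2-phenylethyl)-5,6,7,8-tetrahydro-4H-chromen-4-one | O=c1cc(CCc2ccccc2)oc2c1[C@@H](O)[C@@H](OC1(C)C)[C@@H](O1)[C@@H]2O[Si](C)(C)C(C)(C)C
F3 | step 17 | 7-(benzyloxy)-2-(2-phenylethyl)-6-(4,4,5,5-tetramethyl-1,3,2-dioxaborolan-2-yl)-4H-chromen-4-one | O=c1cc(CCc2ccccc2)oc2cc(OCc3ccccc3)c(B3OC(C)(C)C(C)(C)O3)cc12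
F4 | step 17 | 7-(benzyloxy)-6-hydroxy-2-(2-phenylethyl)-4H-chromen-4-one | O=c1cc(CCc2ccccc2)oc2cc(OCc3ccccc3)c(O)cc12
F5 | step 13 | (3S,4R,5R,6S)-3-(tert-butyldimethylsilyloxy)-4,5-(isopropylidenedioxy)-2-methoxy-6-(4-methoxybenzyloxy)cyclohex-1-ene-1-carbaldehyde | COC1=C(C=O)[C@H](OCc2ccc(OC)cc2)[C@@H](OC2(C)C)[C@@H](O2)[C@@H]1O[Si](C)(C)C(C)(C)C
F6 | step 13 | 1-hydroxy-1-[(3S,4R,5R,6S)-3-(tert-butyldimethylsilyloxy)-4,5-(isopropylidenedioxy)-2-methoxy-6-(4-methoxybenzyloxy)cyclohex-1-en-1-yl]-5-phenylpentan-3-one (carbinol epimers) | COC1=C(C(O)CC(=O)CCc2ccccc2)[C@H](OCc2ccc(OC)cc2)[C@@H](OC2(C)C)[C@@H](O2)[C@@H]1O[Si](C)(C)C(C)(C)C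
F7 | step 13 | 1-[(3S,4R,5R,6S)-3-(tert-butyldimethylsilyloxy)-4,5-(isopropylidenedioxy)-2-methoxy-6-(4-methoxybenzyloxy)cyclohex-1-en-1-yl]-5-phenylpentane-1,3-dione | COC1=C(C(=O)CC(=O)CCc2ccccc2)[C@H](OCc2ccc(OC)cc2)[C@@H](OC2(C)C)[C@@H](O2)[C@@H]1O[Si](C)(C)C(C)(C)C
F8 | step 18 | 6-bromo-7-hydroxy-2-(2-phenylethyl)-4H-chromen-4-one | O=c1cc(CCc2ccccc2)oc2cc(O)c(Br)cc12
F9 | step 18 | 6-bromo-7-(methoxymethoxy)-2-(2-phenylethyl)-4H-chromen-4-one | COCOc1cc2oc(CCc3ccccc3)cc(=O)c2cc1Br
F10 | step 18 | 6-{[(5S,6R,7R,8S)-8-(tert-butyldimethylsilyloxy)-6,7-(isopropylidenedioxy)-4-oxo-2-(2-phenylethyl)-5,6,7,8-tetrahydro-4H-chromen-5-yl]oxy}-7-(methoxymethoxy)-2-(2-phenylethyl)-4H-chromen-4-one | O=c1cc(CCc2ccccc2)oc2c1[C@H](Oc1cc3c(=O)cc(CCc4ccccc4)oc3cc1OCOC)[C@@H](OC1(C)C)[C@@H](O1)[C@@H]2O[Si](C)(C)C(C)(C)C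
A1 | alternative 1 | 7-(benzyloxy)-6-{[(5S,6R,7R,8S)-6,7,8-tris(benzyloxy)-4-oxo-2-(2-phenylethyl)-5,6,7,8-tetrahydro-4H-chromen-5-yl]oxy}-2-(2-phenylethyl)-4H-chromen-4-one | O=c1cc(CCc2ccccc2)oc2c1[C@H](Oc1cc3c(=O)cc(CCc4ccccc4)oc3cc1OCc1ccccc1)[C@@H](OCc1ccccc1)[C@@H](OCc1ccccc1)[C@@H]2OCc1ccccc1
A2 | alternative 1 | 7-(benzyloxy)-6-{[4,5,6-tris(benzyloxy)-3-(tert-butyldimethylsilyloxy)cyclohex-2-en-1-yl]oxy}-2-(2-phenylethyl)-4H-chromen-4-one (configuration of the target at the four stereocentres) | CC(C)(C)[Si](C)(C)OC1=C[C@H](Oc2cc3c(=O)cc(CCc4ccccc4)oc3cc2OCc2ccccc2)[C@@H](OCc2ccccc2)[C@@H](OCc2ccccc2)[C@@H]1OCc1ccccc1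
A3 | alternative 2 | 6-{[(5S,6R,7R,8S)-8-(tert-butyldimethylsilyloxy)-6,7-(isopropylidenedioxy)-4-oxo-2-(2-phenylethyl)-5,6,7,8-tetrahydro-4H-chromen-5-yl]oxy}-4-oxo-2-(2-phenylethyl)-4H-chromen-7-yl acetate | O=c1cc(CCc2ccccc2)oc2c1[C@H](Oc1cc3c(=O)cc(CCc4ccccc4)oc3cc1OC(C)=O)[C@@H](OC1(C)C)[C@@H](O1)[C@@H]2O[Si](C)(C)C(C)(C)C
A4 | alternative 2 | {3-[(E)-2-{[(5S,6R,7R,8S)-8-(tert-butyldimethylsilyloxy)-6,7-(isopropylidenedioxy)-4-oxo-2-(2-phenylethyl)-5,6,7,8-tetrahydro-4H-chromen-5-yl]oxy}ethenyl]-4-oxo-6-(2-phenylethyl)-4H-pyran-2-yl}acetic acid | O=c1cc(CCc2ccccc2)oc2c1[C@H](O/C=C/c1c(CC(=O)O)oc(CCc3ccccc3)cc1=O)[C@@H](OC1(C)C)[C@@H](O1)[C@@H]2O[Si](C)(C)C(C)(C)C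
A5 | alternative 2 | dienylketene derived from A4 (2-(2-oxoethenyl) in place of 2-(carboxymethyl)) | O=c1cc(CCc2ccccc2)oc2c1[C@H](O/C=C/c1c(C=C=O)oc(CCc3ccccc3)cc1=O)[C@@H](OC1(C)C)[C@@H](O1)[C@@H]2O[Si](C)(C)C(C)(C)C
A6 | alternative 3 | 2,3,4-tris(benzyloxy)-5-hydroxycyclohexanone (mannose-derived, configuration of the target) | O=C1C[C@H](O)[C@@H](OCc2ccccc2)[C@@H](OCc2ccccc2)[C@@H]1OCc1ccccc1
A7 | alternative 3 | methyl 2,3,4-tri-O-benzyl-6-deoxy-α-D-lyxo-hex-5-enopyranoside | CO[C@H]1OC(=C)[C@@H](OCc2ccccc2)[C@H](OCc2ccccc2)[C@@H]1OCc1ccccc1
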